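Both rings are unravelled by cutting C5–C10 and C6=C7. The plan exploits two features: the ring-B enone (C6=C7–C8=O) can arise by dehydrating aldol union of a formyl group on the quaternary ring-fusion carbon C5 with the C7 methylene of a C8 ketone, and C8–C7–C11–C12 is an intact (S)-2-methylsuccinate fragment. In one amine-catalysed operation the enamine of the C6 aldehyde adds through C5 to C10 of a C9=C10 enone (ring A) and C7 then condenses onto C6 (ring B), creating the C5 and C10 stereocentres. The substrate is an acyclic (E)-enone keto aldehyde diester that already carries the syn-aldol-derived C3 silyl ether/C4 ester pair and the C11 centre.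

Key step: step 11

Remarks
- Numbering (target skeleton, used for all intermediates): ring A = C1, C2, C3 (O-angeloyl), C4 (bears ester carbon C15), C5 (bears CH3), C10 (bears H); ring B = C5, C6, C7 (bears C11 with its methyl and ester carbon C12), C8 (C=O), C9, C10.
- Assumption on C5: racemic 2 is used on purpose; compounds 4–21 are pairs of epimers at this one carbon (left open in their SMILES) and both should converge in step 11.
- Assumption on 15: the 4-tert-butyl monoester of (S)-2-methylsuccinic acid is taken as the commercial, regiodefined form of the chiral-pool acid, so the two carboxyl groups need no selective differentiation.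
- Design choice: C6 travels as a dimethyl acetal and the enone is installed last. The peroxide that removes the auxiliary and the ozone that cleaves the vinyl group therefore never meet the enone, and no metathesis substrate holds two alkenes.

Step 1
Reactants: 1 (S)-4-benzyl-2-oxazolidinone; 2 3-methylpent-4-enoic acid (racemic)
Product: 4 (4S)-4-benzyl-3-(3-methylpent-4-enoyl)oxazolidin-2-one (both epimers at the future C5), via mixed pivalic anhydride 3 (not isolated)
Conditions: PivCl, Et3N, THF, −20 °C; then 1, LiCl, −20 °C → rt
Reagents that add atoms: none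
Why: N-acylation of the oxazolidinone by a mixed pivalic anhydride under LiCl/Et3N activation is the standard mild imide synthesis, and the methyl-bearing carbon is deliberately left as a mixture because the key step erases it.

Step 2
Reactants: 4 (4S)-4-benzyl-3-(3-methylpent-4-enoyl)oxazolidin-2-one
Product: 6 (4S)-4-benzyl-3-(4,4-dimethoxy-3-methylbutanoyl)oxazolidin-2-one, via aldehyde 5 (not isolated)
Conditions: O3, CH2Cl2/MeOH (4:1), −78 °C; Me2S, → rt; then HC(OMe)3, TsOH·H2O (cat.), rt; Et3N
Reagents that add atoms: trimethyl orthoformate, COC(OC)OC (net source of both methoxy groups, exchanging with the solvent methanol, CO); ozone, O=[O+][O-] (carbonyl oxygen of 5 only, lost again on acetalisation)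
Why: Ozonolysis with reductive work-up cleaves the only alkene present and acid-catalysed acetalisation with orthoformate as water scavenger follows in the same pot, so C6 is fixed at the aldehyde oxidation level before any other alkene exists.

Step 3
Reactants: 6 (4S)-4-benzyl-3-(4,4-dimethoxy-3-methylbutanoyl)oxazolidin-2-one; 7 pent-4-enal
Product: 10 (4S)-4-benzyl-3-[(2S,3R)-2-(1,1-dimethoxypropan-2-yl)-3-hydroxyhept-6-enoyl]oxazolidin-2-one, via boron enolate 8 (not isolated), via boron aldolate 9 (not isolated)
Conditions: Bu2BOTf (1.05 equiv), i-Pr2NEt, CH2Cl2, 0 °C; then 7, −78 → 0 °C; pH 7 buffer, MeOH, 30% H2O2, 0 °C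
Reagents that add atoms: none
Why: Evans syn-aldol reaction, in which the (Z)-boron enolate reacts through a Zimmerman–Traxler chair on the face away from the benzyl group of the dipole-opposed (S)-auxiliary, setting C4 (S) and C3 (R) syn irrespective of the remote C5 epimer, while the amine-buffered medium should leave the acetal intact.

Step 4
Reactants: 10 (4S)-4-benzyl-3-[(2S,3R)-2-(1,1-dimethoxypropan-2-yl)-3-hydroxyhept-6-enoyl]oxazolidin-2-one
Product: 13 methyl (2S,3R)-2-(1,1-dimethoxypropan-2-yl)-3-hydroxyhept-6-enoate, via lithium percarboxylate 11 (not isolated), via lithium carboxylate 12 (not isolated)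
Conditions: LiOH·H2O, 30% H2O2, THF/H2O (3:1), 0 °C; aq. Na2SO3/NaHCO3; CH2Cl2 wash (returns 1); freeze-dry; MeI, DMF, rt
Reagents that add atoms: hydrogen peroxide, OO (the ester oxygen bound to the acyl carbon); iodomethane, CI
Why: Hydroperoxide cleavage of the exocyclic imide carbonyl (reliable even for hindered acyl groups), sulfite reduction of the peracid salt and direct SN2 O-methylation of the carboxylate keep the γ-hydroxy acetal away from acid, which would close it to a 2-methoxytetrahydrofuran, and touch no stereocentre.

Step 5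
Reactants: 13 methyl (2S,3R)-2-(1,1-dimethoxypropan-2-yl)-3-hydroxyhept-6-enoate
Product: 14 methyl (2S,3R)-3-[(tert-butyldimethylsilyl)oxy]-2-(1,1-dimethoxypropan-2-yl)hept-6-enoate
Conditions: TBSCl, imidazole, DMAP (cat.), DMF, rt → 40 °C
Reagents that add atoms: tert-butyldimethylsilyl chloride, CC(C)(C)[Si](C)(C)Cl
Why: Imidazole-mediated silylation of the secondary alcohol under basic conditions, chosen over a silyl triflate because the latter would activate the dimethyl acetal.

Step 6
Reactants: 15 (2S)-4-tert-butoxy-2-methyl-4-oxobutanoic acid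
Product: 16 4-tert-butyl 1-methyl (2S)-2-methylbutanedioate
Conditions: MeI, K2CO3, DMF, rt
Reagents that add atoms: iodomethane, CI
Why: SN2 O-alkylation of the carboxylate esterifies the hindered carboxyl next to the stereocentre without touching the tert-butyl ester, and carbonate does not enolise a simple ester α-carbon.

Step 7
Reactants: 16 4-tert-butyl 1-methyl (2S)-2-methylbutanedioate
Product: 18 methyl (2S)-4-[methoxy(methyl)amino]-2-methyl-4-oxobutanoate, via acid 17 (not isolated)
Conditions: TFA/CH2Cl2 (1:2), rt; evaporate; then MeNHOMe·HCl, EDC·HCl, i-Pr2NEt, CH2Cl2, 0 °C → rt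
Reagents that add atoms: N,O-dimethylhydroxylamine hydrochloride, CNOC.Cl
Why: Acidolysis removes only the tert-butyl ester (loss of isobutene) and carbodiimide coupling converts the freed, unhindered carboxyl into the Weinreb amide, so the future ketone carbon C8 is defined without any regioselective step.

Step 8
Reactants: 18 methyl (2S)-4-[methoxy(methyl)amino]-2-methyl-4-oxobutanoate
Product: 19 methyl (2S)-2-methyl-4-oxohex-5-enoate
Conditions: vinylMgBr (1.2 equiv), THF, −40 → 0 °C; inverse quench into cold 1 M HCl
Reagents that add atoms: vinylmagnesium bromide, C=C[Mg]Br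
Why: Weinreb ketone synthesis, in which the chelated tetrahedral adduct stops at the ketone stage and the amide reacts ahead of the α-branched methyl ester, while the acidic inverse quench protonates the released amine before it can add to the vinyl ketone.

Step 9
Reactants: 14 methyl (2S,3R)-3-[(tert-butyldimethylsilyl)oxy]-2-(1,1-dimethoxypropan-2-yl)hept-6-enoate; 19 methyl (2S)-2-methyl-4-oxohex-5-enoate (3 equiv)
Product: 20 dimethyl (2S,5E,9R,10S)-9-[(tert-butyldimethylsilyl)oxy]-10-(1,1-dimethoxypropan-2-yl)-2-methyl-4-oxoundec-5-enedioate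
Conditions: Hoveyda–Grubbs II (5 mol %), CH2Cl2, 40 °C
Reagents that add atoms: none
Why: Olefin cross-metathesis of a type I terminal alkene with a type II vinyl ketone favours the cross product and should give the (E)-enone under thermodynamic control, and 14 holds no second alkene that could ring-close.

Step 10
Reactants: 20 dimethyl (2S,5E,9R,10S)-9-[(tert-butyldimethylsilyl)oxy]-10-(1,1-dimethoxypropan-2-yl)-2-methyl-4-oxoundec-5-enedioate
Product: 21 dimethyl (2S,5E,9R,10S)-9-[(tert-butyldimethylsilyl)oxy]-2-methyl-4-oxo-10-(1-oxopropan-2-yl)undec-5-enedioate (the acyclic keto aldehyde)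
Conditions: Amberlyst-15, acetone/H2O (20:1), rt
Reagents that add atoms: water, O
Why: Mild acid-catalysed acetal hydrolysis (transacetalisation to acetone) should free the C6 aldehyde while the secondary TBS ether, both methyl esters and the enone persist.

Step 11
Reactants: 21 dimethyl (2S,5E,9R,10S)-9-[(tert-butyldimethylsilyl)oxy]-2-methyl-4-oxo-10-(1-oxopropan-2-yl)undec-5-enedioate
Product: 24 methyl (1S,2R,4aS,8aS)-2-[(tert-butyldimethylsilyl)oxy]-7-[(2S)-1-methoxy-1-oxopropan-2-yl]-8a-methyl-6-oxo-1,2,3,4,4a,5,6,8a-octahydronaphthalene-1-carboxylate, via Michael adduct 22 (not isolated), via aldol 23 (not isolated)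
Conditions: 9-amino-9-deoxy-epi-quinidine or 9-amino-9-deoxy-epi-quinine (20 mol %, whichever series gives the 8aS enone), TFA (40 mol %), toluene (0.05 M), 25 °C; then 50 °C
Reagents that add atoms: none
Why: The primary amine condenses with the C6 aldehyde and the imine tautomerises to the C5=C6 enamine, which merges both C5 epimers and adds through C5 to C10 of the acid-activated C9=C10 enone; after hydrolysis to keto aldehyde 22 the same amine–acid pair forms the C7 enamine of the C8 ketone, which attacks the C6 aldehyde to give aldol 23 and, by loss of water, the C6=C7 enone 24. The closest known reaction type is the amine-catalysed intramolecular Michael addition of an aldehyde to an enone followed by Robinson-type aldol condensation. Ring A closes in the 6-exo-trig mode (C5–C10) and ring B in the 6-(enolendo)-exo-trig mode (C7–C6), whereas enolisation towards C9 could only lead to a four-membered ring and is unproductive. C10 is set by the substrate through a chair-like transition state with the C3 silyl ether and the enone arm equatorial and the C4 ester axial, where it escapes allylic 1,3-strain with the fully substituted enamine carbon C5. C5 is set by the enamine face that meets C10: the catalyst, which can hold the enone carbonyl through its protonated quinuclidine, is relied on to favour the mode with C6 axial and the C5 methyl equatorial, which places the formyl group and the ketone arm cis on ring A as the cis-fused product requires. C3 and C4 are spectators because no strong base is present, and C11 stays a simple ester α-carbon with no second activating group until water is lost at the very end.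

Step 12
Reactants: 24 methyl (1S,2R,4aS,8aS)-2-[(tert-butyldimethylsilyl)oxy]-7-[(2S)-1-methoxy-1-oxopropan-2-yl]-8a-methyl-6-oxo-1,2,3,4,4a,5,6,8a-octahydronaphthalene-1-carboxylate
Product: 25 methyl (1S,2R,4aS,8aS)-2-hydroxy-7-[(2S)-1-methoxy-1-oxopropan-2-yl]-8a-methyl-6-oxo-1,2,3,4,4a,5,6,8a-octahydronaphthalene-1-carboxylate
Conditions: HF·pyridine, pyridine/THF, 0 °C → rt
Reagents that add atoms: none
Why: Fluoride-driven desilylation in a buffered, weakly acidic medium removes the TBS ether without base, so neither retro-aldol cleavage of the β-hydroxy ester nor migration of the C6=C7 bond towards C11 is expected.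

Step 13
Reactants: 25 methyl (1S,2R,4aS,8aS)-2-hydroxy-7-[(2S)-1-methoxy-1-oxopropan-2-yl]-8a-methyl-6-oxo-1,2,3,4,4a,5,6,8a-octahydronaphthalene-1-carboxylate; 26 angelic acid
Product: 28 methyl (1S,2R,4aS,8aS)-7-[(2S)-1-methoxy-1-oxopropan-2-yl]-8a-methyl-2-{[(2Z)-2-methylbut-2-enoyl]oxy}-6-oxo-1,2,3,4,4a,5,6,8a-octahydronaphthalene-1-carboxylate (target), via mixed anhydride 27 (not isolated)
Conditions: 26, 2,4,6-Cl3C6H2COCl, Et3N, toluene, rt; then 25, toluene, 80 °C (no DMAP)
Reagents that add atoms: none
Why: Yamaguchi-type esterification, in which the alcohol attacks the less hindered angeloyl carbonyl of the mixed anhydride with retention at C3 (the C–O bond is not broken), and leaving out a nucleophilic catalyst avoids the addition–elimination that would isomerise the (Z)-angelate to the (E)-tiglate.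

Compound list
1 | (S)-4-benzyl-2-oxazolidinone | O=C1N[C@@H](Cc2ccccc2)CO1 | starting material
2 | 3-methylpent-4-enoic acid (racemic) | C=CC(C)CC(=O)O | starting material
3 | 3-methylpent-4-enoic pivalic anhydride (not isolated) | C=CC(C)CC(=O)OC(=O)C(C)(C)C | intermediate
4 | (4S)-4-benzyl-3-(3-methylpent-4-enoyl)oxazolidin-2-one (C5 epimers) | C=CC(C)CC(=O)N1[C@@H](Cc2ccccc2)COC1=O | intermediate
5 | (4S)-4-benzyl-3-(3-methyl-4-oxobutanoyl)oxazolidin-2-one (not isolated) | O=CC(C)CC(=O)N1[C@@H](Cc2ccccc2)COC1=O | intermediate
6 | (4S)-4-benzyl-3-(4,4-dimethoxy-3-methylbutanoyl)oxazolidin-2-one (C5 epimers) | COC(OC)C(C)CC(=O)N1[C@@H](Cc2ccccc2)COC1=O | intermediate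
7 | pent-4-enal | C=CCCC=O | starting material
8 | (Z)-dibutylboron enolate of 6 (not isolated) | CCCCB(CCCC)O/C(N1[C@@H](Cc2ccccc2)COC1=O)=C\C(C)C(OC)OC | intermediate
9 | dibutylboron aldolate of 10 (not isolated) | COC(OC)C(C)[C@H](C(=O)N1[C@@H](Cc2ccccc2)COC1=O)[C@H](OB(CCCC)CCCC)CCC=C | intermediate
10 | (4S)-4-benzyl-3-[(2S,3R)-2-(1,1-dimethoxypropan-2-yl)-3-hydroxyhept-6-enoyl]oxazolidin-2-one | COC(OC)C(C)[C@H](C(=O)N1[C@@H](Cc2ccccc2)COC1=O)[C@H](O)CCC=C | intermediate
11 | lithium (2S,3R)-2-(1,1-dimethoxypropan-2-yl)-3-hydroxyhept-6-eneperoxoate (not isolated) | COC(OC)C(C)[C@H](C(=O)O[O-])[C@H](O)CCC=C.[Li+] | intermediate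
12 | lithium (2S,3R)-2-(1,1-dimethoxypropan-2-yl)-3-hydroxyhept-6-enoate (not isolated) | COC(OC)C(C)[C@H](C(=O)[O-])[C@H](O)CCC=C.[Li+] | intermediate
13 | methyl (2S,3R)-2-(1,1-dimethoxypropan-2-yl)-3-hydroxyhept-6-enoate | COC(OC)C(C)[C@H](C(=O)OC)[C@H](O)CCC=C | intermediate
14 | methyl (2S,3R)-3-[(tert-butyldimethylsilyl)oxy]-2-(1,1-dimethoxypropan-2-yl)hept-6-enoate | COC(OC)C(C)[C@H](C(=O)OC)[C@H](O[Si](C)(C)C(C)(C)C)CCC=C | intermediate
15 | (2S)-4-tert-butoxy-2-methyl-4-oxobutanoic acid, the 4-tert-butyl monoester of (S)-2-methylsuccinic acid | CC(C)(C)OC(=O)C[C@H](C)C(=O)O | starting material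
16 | 4-tert-butyl 1-methyl (2S)-2-methylbutanedioate | CC(C)(C)OC(=O)C[C@H](C)C(=O)OC | intermediate
17 | (3S)-4-methoxy-3-methyl-4-oxobutanoic acid (not isolated) | OC(=O)C[C@H](C)C(=O)OC | intermediate
18 | methyl (2S)-4-[methoxy(methyl)amino]-2-methyl-4-oxobutanoate | CON(C)C(=O)C[C@H](C)C(=O)OC | intermediate
19 | methyl (2S)-2-methyl-4-oxohex-5-enoate | C=CC(=O)C[C@H](C)C(=O)OC | intermediate
20 | dimethyl (2S,5E,9R,10S)-9-[(tert-butyldimethylsilyl)oxy]-10-(1,1-dimethoxypropan-2-yl)-2-methyl-4-oxoundec-5-enedioate | COC(OC)C(C)[C@H](C(=O)OC)[C@H](O[Si](C)(C)C(C)(C)C)CC/C=C/C(=O)C[C@H](C)C(=O)OC | intermediate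
21 | dimethyl (2S,5E,9R,10S)-9-[(tert-butyldimethylsilyl)oxy]-2-methyl-4-oxo-10-(1-oxopropan-2-yl)undec-5-enedioate (acyclic keto aldehyde, C5 epimers) | O=CC(C)[C@H](C(=O)OC)[C@H](O[Si](C)(C)C(C)(C)C)CC/C=C/C(=O)C[C@H](C)C(=O)OC | intermediate
22 | methyl (1S,2R,3S,6R)-6-[(tert-butyldimethylsilyl)oxy]-2-formyl-3-[(4S)-5-methoxy-4-methyl-2,5-dioxopentyl]-2-methylcyclohexane-1-carboxylate (ring-A Michael adduct, formyl and ketone arm cis; not isolated) | CC(C)(C)[Si](C)(C)O[C@@H]1CC[C@@H](CC(=O)C[C@H](C)C(=O)OC)[C@](C=O)(C)[C@@H]1C(=O)OC | intermediate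
23 | bicyclic β-hydroxy ketone, C6 carbinol and C7 methine of either configuration (not isolated) | CC(C)(C)[Si](C)(C)O[C@@H]1CC[C@H]2CC(=O)C([C@H](C)C(=O)OC)C(O)[C@@]2(C)[C@@H]1C(=O)OC | intermediate
24 | methyl (1S,2R,4aS,8aS)-2-[(tert-butyldimethylsilyl)oxy]-7-[(2S)-1-methoxy-1-oxopropan-2-yl]-8a-methyl-6-oxo-1,2,3,4,4a,5,6,8a-octahydronaphthalene-1-carboxylate | CC(C)(C)[Si](C)(C)O[C@@H]1CC[C@H]2CC(=O)C([C@H](C)C(=O)OC)=C[C@@]2(C)[C@@H]1C(=O)OC | intermediate
25 | methyl (1S,2R,4aS,8aS)-2-hydroxy-7-[(2S)-1-methoxy-1-oxopropan-2-yl]-8a-methyl-6-oxo-1,2,3,4,4a,5,6,8a-octahydronaphthalene-1-carboxylate | O[C@@H]1CC[C@H]2CC(=O)C([C@H](C)C(=O)OC)=C[C@@]2(C)[C@@H]1C(=O)OC | intermediate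
26 | angelic acid, (2Z)-2-methylbut-2-enoic acid | C/C=C(/C)C(=O)O | starting material
27 | angelic 2,4,6-trichlorobenzoic anhydride (not isolated) | C/C=C(/C)C(=O)OC(=O)c1c(Cl)cc(Cl)cc1Cl | intermediate
28 | CNP0265265.1, methyl (1S,2R,4aS,8aS)-7-[(2S)-1-methoxy-1-oxopropan-2-yl]-8a-methyl-2-{[(2Z)-2-methylbut-2-enoyl]oxy}-6-oxo-1,2,3,4,4a,5,6,8a-octahydronaphthalene-1-carboxylate | C/C=C(/C)C(=O)O[C@@H]1CC[C@H]2CC(=O)C([C@H](C)C(=O)OC)=C[C@@]2(C)[C@@H]1C(=O)OC | target

Total step count: 13. Longest linear sequence: 10 steps (steps 1–5 and 9–13); the vinyl ketone arm (steps 6–8) is a 3-step branch.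

Steps most likely to fail

1. Step 11. The enamine may meet C10 with poor facial selectivity at C5 (a mismatched pairing of catalyst and substrate), the enone may drift out of conjugation through a dienamine, or the sequence may stall at the ring-A stage. The fallback replaces catalytic control by a stoichiometric chiral imine and sets out from 21. Condensation with (R)-1-phenylethylamine (4 Å sieves, CH2Cl2) should give the (R)-1-phenylethyl aldimine F1. Warming in toluene lets its secondary-enamine tautomer add to the enone through the compact, internally proton-transferring chair known from the deracemising Michael reaction of chiral imines, giving the cyclised aldimine F2. Buffered aqueous acetic acid then releases the keto aldehyde, so the fallback comes back to the route at 22. This compound is isolated, its C5 configuration is checked, and it is closed to 24 with pyrrolidinium acetate in a separate aldol condensation. The enantiomer of the amine is chosen to match the substrate.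

2. Step 13. Acylation of the hindered C3 alcohol next to the C4 ester may be slow, and prolonged heating with base invites Z-to-E isomerisation of the angeloyl unit or elimination across C3–C4. The fallback builds the Z-alkene on the molecule and sets out from 25. Esterification (DCC, DMAP, CH2Cl2) with 2-[bis(2,2,2-trifluoroethoxy)phosphoryl]propanoic acid, a saturated acid that cannot isomerise, should give the phosphonopropionate ester F3. A Still–Gennari olefination with acetaldehyde (KHMDS, 18-crown-6, THF, −78 °C; the phosphonate is by far the most acidic site) then forms the (Z)-2-methylbut-2-enoate and comes back to the route at 28.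

3. Step 8. The Grignard reagent may attack the methyl ester, the released hydroxylamine or a second vinyl unit may add to the product in conjugate fashion, and the vinyl ketone may polymerise on concentration. The fallback replaces nucleophilic addition by an acyl cross-coupling and sets out from 16. After the TFA cleavage, acid 17 is isolated this time and converted with oxalyl chloride and catalytic DMF into the acid chloride F4. A Stille acylation with tributyl(vinyl)stannane (BnPd(PPh3)2Cl, THF, 50 °C) should give the vinyl ketone under neutral conditions and comes back to the route at 19.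

Further compounds
F1 | step 11 | (R)-1-phenylethyl aldimine of keto aldehyde 21 | c1ccccc1[C@@H](C)N=CC(C)[C@H](C(=O)OC)[C@H](O[Si](C)(C)C(C)(C)C)CC/C=C/C(=O)C[C@H](C)C(=O)OC
F2 | step 11 | cyclised aldimine, the (R)-1-phenylethyl imine of 22 | CC(C)(C)[Si](C)(C)O[C@@H]1CC[C@@H](CC(=O)C[C@H](C)C(=O)OC)[C@](C=N[C@H](C)c2ccccc2)(C)[C@@H]1C(=O)OC
F3 | step 13 | 2-[bis(2,2,2-trifluoroethoxy)phosphoryl]propanoate ester of 25 | CC(P(=O)(OCC(F)(F)F)OCC(F)(F)F)C(=O)O[C@@H]1CC[C@H]2CC(=O)C([C@H](C)C(=O)OC)=C[C@@]2(C)[C@@H]1C(=O)OC
F4 | step 8 | methyl (2S)-4-chloro-2-methyl-4-oxobutanoate | ClC(=O)C[C@H](C)C(=O)OC
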